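**Retrosynthetic overview**
1. Open both imidazoles of Lepidine C at once (two-directional imidate → amidine → aminoacetal cyclisation). This leads back to a diaryl ether bis(arylacetonitrile).
2. That bis-nitrile is a hidden pseudo-dimer of one C8 unit, 3-oxyphenylacetonitrile. The C–O bond is cut to an unfunctionalised arene C–H (para to OMe) and a free phenol O–H, not to an aryl halide, so the union is not an Ullmann, SNAr or Chan–Lam coupling.
3. Key pair of steps: para-selective C–H λ3-iodanation of the anisole half (mesityl as dummy ligand) makes it an aryl-cation equivalent, and Cu(I)/Cu(III) aryl transfer to the phenol half forges the ether.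
4. Ring order: both benzene rings are bought, the diaryl ether is made first, and the two imidazole rings are formed last and simultaneously.

**Assumption:** Lepidine C has no stereocentre or other stereogenic element (the diaryl ether rotates freely). It is therefore achiral, "single enantiomer" needs no stereocontrol, and the N–H tautomers of each imidazole are one compound.

**Step 1**
Reactants: 1 (3-methoxyphenyl)acetonitrile; 2 (diacetoxyiodo)mesitylene (iodomesitylene diacetate)
Product: 3 [2-(cyanomethyl)-4-methoxyphenyl](2,4,6-trimethylphenyl)iodonium triflate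
Conditions: TfOH (1.1 equiv), CH2Cl2, 0 °C to rt, 2 h; precipitate with Et2O
Reagents that add atoms: trifluoromethanesulfonic acid, OS(=O)(=O)C(F)(F)F
Why: Electrophilic aromatic C–H λ3-iodanation (acid-promoted diaryliodonium salt synthesis), in which acid-activated 2 attacks the most nucleophilic position of 1, para to OMe (the site also taken in halogenation), while the nitrile and benzylic CH2 are inert and no stereocentre is formed.

**Step 2**
Reactants: 3 [2-(cyanomethyl)-4-methoxyphenyl](2,4,6-trimethylphenyl)iodonium triflate; 4 (3-hydroxyphenyl)acetonitrile
Product: 5 2-{2-[3-(cyanomethyl)phenoxy]-5-methoxyphenyl}acetonitrile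
Conditions: 3 (1.2 equiv), Cu(MeCN)4PF6 (10 mol %), K2CO3 (1.5 equiv), 1,2-dichloroethane, rt to 40 °C, N2
Reagents that add atoms: none
Why: Proposed new method: Cu(I) adds oxidatively into the less hindered and more electron-rich aryl–I(III) bond of 3 (the mesityl group flanked by two ortho methyls stays on iodine and leaves as iodomesitylene), the aryl–Cu(III) species binds the phenoxide of 4 and reductively eliminates the diaryl ether, so steps 1 and 2 together are a formal para-selective C–H/O–H cross-coupling, the closest known reaction types being the Cu-catalysed para-selective C–H amination of electron-rich arenes through aryl(mesityl)iodonium salts and the O-arylation of phenols with diaryliodonium salts, and no stereocentre is formed.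

**Step 3**
Reactants: 5 2-{2-[3-(cyanomethyl)phenoxy]-5-methoxyphenyl}acetonitrile
Product: 6 bis(methyl imidate) dihydrochloride, methyl 2-{2-[3-(2-imino-2-methoxyethyl)phenoxy]-5-methoxyphenyl}ethanimidate dihydrochloride
Conditions: HCl (4 M in dioxane, excess), MeOH (6 equiv), 0 to 4 °C, 48 h; evaporate, triturate with Et2O
Reagents that add atoms: methanol, CO; hydrogen chloride, Cl
Why: Two-fold Pinner reaction, in which both unhindered arylacetonitriles are protonated and trapped by methanol under anhydrous conditions that leave the aryl ethers untouched, and no stereocentre is formed.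

**Step 4**
Reactants: 6 bis(methyl imidate) dihydrochloride; 7 aminoacetaldehyde dimethyl acetal (2,2-dimethoxyethanamine)
Product: 9 Lepidine C, via bis-amidine dihydrochloride 8 (not isolated)
Conditions: 7 (2.2 equiv), MeOH, 0 °C to rt, 16 h; then 3 M aq HCl, 80 °C, 3 h; NaOH to pH 10, extract
Reagents that add atoms: none
Why: Two-fold amidine synthesis from the Pinner salt followed by the classical aminoacetal imidazole synthesis (acid unmasks each acetal, the free amidine NH condenses on the aldehyde and loss of methanol aromatises the ring), a redox-neutral sequence that never exposes the benzylic CH2 groups to an oxidant and creates no stereocentre.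

**Compound list**
1 | (3-methoxyphenyl)acetonitrile | COc1cccc(CC#N)c1 | starting material
2 | (diacetoxyiodo)mesitylene | CC(=O)OI(OC(C)=O)c1c(C)cc(C)cc1C | starting material
3 | [2-(cyanomethyl)-4-methoxyphenyl](2,4,6-trimethylphenyl)iodonium triflate | COc1ccc([I+]c2c(C)cc(C)cc2C)c(CC#N)c1.[O-]S(=O)(=O)C(F)(F)F | intermediate
4 | (3-hydroxyphenyl)acetonitrile | N#CCc1cccc(O)c1 | starting material
5 | 2-{2-[3-(cyanomethyl)phenoxy]-5-methoxyphenyl}acetonitrile | COc1ccc(Oc2cccc(CC#N)c2)c(CC#N)c1 | intermediate
6 | bis(methyl imidate) dihydrochloride of 5 | COc1ccc(Oc2cccc(CC(=N)OC)c2)c(CC(=N)OC)c1.Cl.Cl | intermediate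
7 | aminoacetaldehyde dimethyl acetal | NCC(OC)OC | starting material
8 | bis[N-(2,2-dimethoxyethyl)amidine] dihydrochloride (not isolated) | COc1ccc(Oc2cccc(CC(=N)NCC(OC)OC)c2)c(CC(=N)NCC(OC)OC)c1.Cl.Cl | intermediate
9 | Lepidine C (achiral) | COc1ccc(Oc2cccc(Cc3ncc[nH]3)c2)c(Cc2ncc[nH]2)c1 | target

**Total step count:** 4. **Longest linear sequence:** 4 steps (1 → 3 → 5 → 6 → 9).

**Steps most likely to fail, with fallbacks**

The riskiest is step 2. Mesityl transfer, C-arylation, or base-induced decay of 3 through its acidified benzylic CH2 could outrun the wanted aryl transfer. The fallback gives up the iodane and retreats to the conventional aryl halide union. It sets out from 1, which is brominated para to OMe (NBS, MeCN, 0 °C to rt) to give 2-(2-bromo-5-methoxyphenyl)acetonitrile F1. This bromide is joined to 4 by a ligand-accelerated Ullmann ether synthesis (CuI, picolinic acid, K3PO4, DMSO, 90 °C). The fallback comes back to the route at 5.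

Second is step 1. The bulky iodane might give regioisomers or oxidative biaryl coupling of the anisole. The fallback reverses the roles so that the anisole half carries the iodine. It sets out from 1, which is iodinated (NIS, cat. TFA, MeCN) to give 2-(2-iodo-5-methoxyphenyl)acetonitrile F2. F2 is oxidised at iodine (mCPBA, TsOH·H2O, MeCN) and trapped with 1,3,5-trimethoxybenzene to give [2-(cyanomethyl)-4-methoxyphenyl](2,4,6-trimethoxyphenyl)iodonium tosylate F3. The very electron-rich trimethoxyphenyl ligand is not transferred, so metal-free ligand coupling with 4 (K2CO3, toluene/MeCN, 60–80 °C) delivers the ether. This fallback bypasses 3 and comes back to the route at 5.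

Third is step 4. A double cyclisation in hot aqueous acid competes with amidine hydrolysis. The fallback replaces the redox-neutral acetal cyclisation by ring closure at the dihydro level followed by aromatisation. It sets out from 6, which is condensed with ethylenediamine (2.1 equiv, MeOH, 0 °C to reflux) to give the bis-imidazoline 2-{2-[3-(4,5-dihydro-1H-imidazol-2-ylmethyl)phenoxy]-5-methoxybenzyl}-4,5-dihydro-1H-imidazole F4. Both rings are then dehydrogenated (10 % Pd/C, refluxing xylene). The fallback comes back to the route at 9.

**Further compounds**
F1 | step 2 | 2-(2-bromo-5-methoxyphenyl)acetonitrile | COc1ccc(Br)c(CC#N)c1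
F2 | step 1 | 2-(2-iodo-5-methoxyphenyl)acetonitrile | COc1ccc(I)c(CC#N)c1
F3 | step 1 | [2-(cyanomethyl)-4-methoxyphenyl](2,4,6-trimethoxyphenyl)iodonium 4-methylbenzenesulfonate | COc1ccc([I+]c2c(OC)cc(OC)cc2OC)c(CC#N)c1.Cc1ccc(cc1)S(=O)(=O)[O-]
F4 | step 4 | 2-{2-[3-(4,5-dihydro-1H-imidazol-2-ylmethyl)phenoxy]-5-methoxybenzyl}-4,5-dihydro-1H-imidazole | COc1ccc(Oc2cccc(CC3=NCCN3)c2)c(CC2=NCCN2)c1
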